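**Strategy.** The target is the hydroarylation dimer of a single chromene monomer: C6 of one unit (ring A) is bonded to C4 of the other (ring B). The plan therefore rests on that monomer, whose 2,2-dimethyl-2H-pyran ring is closed by forming its C2–C3 bond. The key step exploits the O1–C2(CH3)2 unit as a latent aryl isopropyl ether and C3=C4 as a latent ortho ethynyl group: a platinum-triggered 1,5-hydride shift from the isopropyl methine to the alkyne, followed by C–C closure, isomerises a 2-ethynylaryl isopropyl ether to the chromene in one redox-neutral operation. A chiral phosphoric acid then dimerises the deprotected monomer and sets the C4 stereocenter.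

Key step: step 7

Remark: compounds 1 and 2 are taken as catalogue chemicals; TRIP is used to deliver the (4R) product in step 9, with the face chosen by the catalyst enantiomer.

Step 1
Reactants: 1 4-bromo-3,5-dimethoxybenzaldehyde; 2 diethyl (4-methoxybenzyl)phosphonate
Product: 3 (E)-2-bromo-1,3-dimethoxy-5-[2-(4-methoxyphenyl)ethenyl]benzene
Conditions: NaH, THF, 0 °C to rt
Reagents that add atoms: none
Why: Horner–Wadsworth–Emmons olefination of an aromatic aldehyde with a benzylic phosphonate anion should give the (E)-stilbene, the aryl bromide being inert to NaH at this temperature.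

Step 2
Reactants: 3 (E)-2-bromo-1,3-dimethoxy-5-[2-(4-methoxyphenyl)ethenyl]benzene
Product: 4 2-bromo-1,3-dimethoxy-5-[2-(4-methoxyphenyl)ethyl]benzene
Conditions: H2 (1 atm), 5% Pt/C (sulfided), EtOAc, rt
Reagents that add atoms: none
Why: Heterogeneous hydrogenation over sulfided platinum on carbon should saturate the stilbene double bond while leaving the aryl C–Br bond intact.

Step 3
Reactants: 4 2-bromo-1,3-dimethoxy-5-[2-(4-methoxyphenyl)ethyl]benzene
Product: 5 2-bromo-3-methoxy-5-[2-(4-methoxyphenyl)ethyl]phenol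
Conditions: NaSEt, DMF, 110 °C; then cold dilute aq. HCl
Reagents that add atoms: none
Why: Nucleophilic (SN2) demethylation by thiolate should stop after one methyl group of the symmetric bromodimethoxy ring because the phenoxide formed deactivates the second ether, while the methoxy group of the 4-alkylanisole ring, with its poorer phenoxide leaving group, should react more slowly.

Step 4
Reactants: 5 2-bromo-3-methoxy-5-[2-(4-methoxyphenyl)ethyl]phenol
Product: 6 6-bromo-5-methoxy-3-[2-(4-methoxyphenyl)ethyl]-2-(3-methylbut-2-en-1-yl)phenol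
Conditions: NaH, toluene, 0 °C; then prenyl bromide, rt to 40 °C
Reagents that add atoms: prenyl bromide (1-bromo-3-methylbut-2-ene), CC(C)=CCBr
Why: Ortho C-alkylation of a sodium phenoxide in a non-coordinating solvent proceeds through a contact ion pair that delivers the allylic halide to the ortho carbon, and only one ortho position is free here because the other carries bromine.

Step 5
Reactants: 6 6-bromo-5-methoxy-3-[2-(4-methoxyphenyl)ethyl]-2-(3-methylbut-2-en-1-yl)phenol
Product: 7 2-bromo-1-methoxy-5-[2-(4-methoxyphenyl)ethyl]-4-(3-methylbut-2-en-1-yl)-3-(propan-2-yloxy)benzene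
Conditions: 2-iodopropane, Cs2CO3, DMF, 50 °C
Reagents that add atoms: 2-iodopropane, CC(C)I
Why: Williamson etherification of the cesium phenoxide with a secondary iodide should install the isopropyl group on the oxygen next to the prenyl group, which is the future ring oxygen.

Step 6
Reactants: 7 2-bromo-1-methoxy-5-[2-(4-methoxyphenyl)ethyl]-4-(3-methylbut-2-en-1-yl)-3-(propan-2-yloxy)benzene
Product: 9 2-ethynyl-1-methoxy-5-[2-(4-methoxyphenyl)ethyl]-4-(3-methylbut-2-en-1-yl)-3-(propan-2-yloxy)benzene, via trimethylsilyl alkyne 8 (not isolated)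
Conditions: PdCl2(PhCN)2 (3 mol%), [(t-Bu)3PH]BF4 (6 mol%), CuI (2 mol%), i-Pr2NH, trimethylsilylacetylene, dioxane, 45 °C; then K2CO3 (cat.), MeOH, rt
Reagents that add atoms: trimethylsilylacetylene, C#C[Si](C)(C)C
Why: Sonogashira coupling with the bulky electron-rich phosphine P(t-Bu)3 engages electron-rich, doubly ortho-substituted aryl bromides under mild conditions, and methanolysis of the C–Si bond should then free the terminal alkyne in the same flask.

Step 7
Reactants: 9 2-ethynyl-1-methoxy-5-[2-(4-methoxyphenyl)ethyl]-4-(3-methylbut-2-en-1-yl)-3-(propan-2-yloxy)benzene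
Product: 10 5-methoxy-7-[2-(4-methoxyphenyl)ethyl]-2,2-dimethyl-8-(3-methylbut-2-en-1-yl)-2H-chromene
Conditions: PtI4 (10 mol%), MeCN, 100 °C, sealed tube, high dilution
Reagents that add atoms: none
Why: Proposed new method: PtI4 binds the terminal alkyne and slips toward the terminal carbon, so that positive charge builds at the aryl-bound alkyne carbon (stabilised by the two ortho oxygens), and the isopropyl methine hydrogen is transferred to that carbon as hydride through a six-membered transition state (1,5-shift) anti to platinum, giving an aryloxy(dimethyl)oxocarbenium ion and a (Z)-alkenylplatinum species with the metal cis to the arene. The platinum-bearing carbon then attacks the oxocarbenium carbon, forming the C2–C3 bond of the pyran ring and releasing the catalyst, so that the ether/alkyne pair is isomerised to the 2,2-dimethyl-2H-chromene without change of formula. The closest known reaction types are the platinum- and gold-catalysed hydride-shift hydroalkylation of terminal alkynes by tethered alkyl ethers and the Lewis-acid-catalysed 1,5-hydride shift/cyclization of ortho-alkoxybenzylidene malonates to benzopyrans; the untested element is the pairing of an aryl isopropyl ether donor with an unactivated ortho ethynyl acceptor. The six-membered ring is closed in a 6-endo-trig mode with respect to the C=O+ bond of the oxocarbenium ion. No stereocenter is formed. The step needs the hydride to come from the isopropyl group and not from the methoxy group on the other flank of the alkyne, which the tertiary versus primary C–H bond (dimethyl-substituted versus unsubstituted oxocarbenium ion) should secure; attack of either ether oxygen on the alkyne should be unproductive because neither methyl nor isopropyl migrates readily from an oxonium ion, and the prenyl group, meta to the alkyne, cannot reach it.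

Step 8
Reactants: 10 5-methoxy-7-[2-(4-methoxyphenyl)ethyl]-2,2-dimethyl-8-(3-methylbut-2-en-1-yl)-2H-chromene
Product: 11 7-[2-(4-hydroxyphenyl)ethyl]-2,2-dimethyl-8-(3-methylbut-2-en-1-yl)-2H-chromen-5-ol
Conditions: NaSEt (excess), DMF, 140 °C; then cold dilute aq. HCl
Reagents that add atoms: none
Why: Excess thiolate at higher temperature should cleave both remaining aryl methyl ethers by SN2 attack on methyl under basic, non-electrophilic conditions that leave the prenyl group and the acid-sensitive 2H-chromene untouched.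

Step 9
Reactants: 11 7-[2-(4-hydroxyphenyl)ethyl]-2,2-dimethyl-8-(3-methylbut-2-en-1-yl)-2H-chromen-5-ol (two molecules)
Product: 12 (4R)-4-{5-hydroxy-7-[2-(4-hydroxyphenyl)ethyl]-2,2-dimethyl-8-(3-methylbut-2-en-1-yl)-2H-chromen-6-yl}-7-[2-(4-hydroxyphenyl)ethyl]-2,2-dimethyl-8-(3-methylbut-2-en-1-yl)-3,4-dihydro-2H-chromen-5-ol
Conditions: TRIP [3,3'-bis(2,4,6-triisopropylphenyl)-1,1'-binaphthyl-2,2'-diyl hydrogen phosphate] (10 mol%, used as whichever enantiomer delivers (4R)-12), toluene, 4 Å molecular sieves, 0 °C, stopped at partial conversion with recovery of 11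
Reagents that add atoms: none
Why: In this chiral-phosphoric-acid-catalysed Friedel–Crafts hydroarylation the acid should protonate C3 of one chromene to give its ortho-quinone methide (C5=O, C4=C4a) hydrogen-bonded to the phosphate, which also binds the 5-OH of a second molecule and directs its only free ring position (C6) onto C4, the face of attack and hence the (4R) configuration being controlled by the 3,3'-aryl groups of the catalyst.

**Compound list**

1 | 4-bromo-3,5-dimethoxybenzaldehyde | COc1cc(C=O)cc(OC)c1Br | starting material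
2 | diethyl (4-methoxybenzyl)phosphonate | CCOP(=O)(Cc1ccc(OC)cc1)OCC | starting material
3 | (E)-2-bromo-1,3-dimethoxy-5-[2-(4-methoxyphenyl)ethenyl]benzene | COc1ccc(/C=C/c2cc(OC)c(Br)c(OC)c2)cc1 | intermediate
4 | 2-bromo-1,3-dimethoxy-5-[2-(4-methoxyphenyl)ethyl]benzene | COc1ccc(CCc2cc(OC)c(Br)c(OC)c2)cc1 | intermediate
5 | 2-bromo-3-methoxy-5-[2-(4-methoxyphenyl)ethyl]phenol | COc1ccc(CCc2cc(O)c(Br)c(OC)c2)cc1 | intermediate
6 | 6-bromo-5-methoxy-3-[2-(4-methoxyphenyl)ethyl]-2-(3-methylbut-2-en-1-yl)phenol | COc1ccc(CCc2cc(OC)c(Br)c(O)c2CC=C(C)C)cc1 | intermediate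
7 | 2-bromo-1-methoxy-5-[2-(4-methoxyphenyl)ethyl]-4-(3-methylbut-2-en-1-yl)-3-(propan-2-yloxy)benzene | COc1ccc(CCc2cc(OC)c(Br)c(OC(C)C)c2CC=C(C)C)cc1 | intermediate
8 | {[2-methoxy-4-[2-(4-methoxyphenyl)ethyl]-5-(3-methylbut-2-en-1-yl)-6-(propan-2-yloxy)phenyl]ethynyl}trimethylsilane | COc1ccc(CCc2cc(OC)c(C#C[Si](C)(C)C)c(OC(C)C)c2CC=C(C)C)cc1 | intermediate
9 | 2-ethynyl-1-methoxy-5-[2-(4-methoxyphenyl)ethyl]-4-(3-methylbut-2-en-1-yl)-3-(propan-2-yloxy)benzene | COc1ccc(CCc2cc(OC)c(C#C)c(OC(C)C)c2CC=C(C)C)cc1 | intermediate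
10 | 5-methoxy-7-[2-(4-methoxyphenyl)ethyl]-2,2-dimethyl-8-(3-methylbut-2-en-1-yl)-2H-chromene | COc1ccc(CCc2cc(OC)c3C=CC(C)(C)Oc3c2CC=C(C)C)cc1 | intermediate
11 | 7-[2-(4-hydroxyphenyl)ethyl]-2,2-dimethyl-8-(3-methylbut-2-en-1-yl)-2H-chromen-5-ol | CC(C)=CCc1c(CCc2ccc(O)cc2)cc(O)c2c1OC(C)(C)C=C2 | intermediate
12 | (4R)-4-{5-hydroxy-7-[2-(4-hydroxyphenyl)ethyl]-2,2-dimethyl-8-(3-methylbut-2-en-1-yl)-2H-chromen-6-yl}-7-[2-(4-hydroxyphenyl)ethyl]-2,2-dimethyl-8-(3-methylbut-2-en-1-yl)-3,4-dihydro-2H-chromen-5-ol | CC(C)=CCc1c(CCc2ccc(O)cc2)c([C@H]2CC(C)(C)Oc3c(CC=C(C)C)c(CCc4ccc(O)cc4)cc(O)c32)c(O)c2c1OC(C)(C)C=C2 | target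

**Step count.** Total: 9 steps. Longest linear sequence: 9 steps (1 to 12).

**Steps most likely to fail**

Step 7. The hydride transfer from the aryl isopropyl ether may be too slow, so that alkyne hydration, oligomerisation or dealkylative attack of an ether oxygen on the activated alkyne takes over. The fallback sets out from 7 and comes back at 10, and forms the same C2–C3 bond by known carbenoid chemistry. Bromine–lithium exchange of 7 (n-BuLi, THF, −78 °C) and acylation with N-methoxy-N-methylacetamide would give the aryl methyl ketone F1. Claisen condensation with 2,2,2-trifluoroethyl trifluoroacetate (LiN(SiMe3)2, THF, −78 °C) would give the trifluoroacetyl diketone F2, and detrifluoroacetylative diazo transfer (MsN3, Et3N, aqueous MeCN) the diazomethyl ketone F3. Rh2(OAc)4 in CH2Cl2 would then insert the carbenoid carbon into the tertiary C–H bond of the ortho isopropoxy group, a known route from ortho-alkoxy diazoacetophenones to chroman-4-ones, to give the chroman-4-one F4. Reduction with NaBH4 in MeOH would give the chroman-4-ol F5, and dehydration (catalytic p-TsOH, toluene, 80 °C) would return to 10.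

Step 9. The attack on the ortho-quinone methide may show poor facial selectivity, and the dimer may react on to higher oligomers or couple through the alkene instead of C6. The fallback sets out from 11 and comes back at 12. Dimerisation with an achiral acid (diphenyl phosphate, CH2Cl2, 0 °C, low conversion with recycling of 11) would give the racemic dimer F6, and the (4R) enantiomer 12 would be separated by preparative HPLC on an amylose tris(3,5-dimethylphenylcarbamate) stationary phase.

Step 4. O-alkylation and para C-alkylation of the phenoxide may compete with the hindered ortho C-alkylation. The fallback sets out from 5 and comes back at 6. O-alkylation with 3-chloro-3-methylbut-1-yne (CuCl2·2H2O cat., DBU, MeCN, 0 °C) would give the 1,1-dimethylpropargyl ether F7. Semi-hydrogenation (H2, Pd/CaCO3 poisoned with Pb(OAc)2, quinoline, EtOAc) would give the 1,1-dimethylallyl ether F8. Aromatic Claisen rearrangement (N,N-diethylaniline, 140 °C) would then deliver the prenyl group to the only free ortho carbon and give 6.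

**Further compounds**

F1 | step 7 | 1-[2-methoxy-4-[2-(4-methoxyphenyl)ethyl]-5-(3-methylbut-2-en-1-yl)-6-(propan-2-yloxy)phenyl]ethan-1-one | COc1ccc(CCc2cc(OC)c(C(C)=O)c(OC(C)C)c2CC=C(C)C)cc1
F2 | step 7 | 4,4,4-trifluoro-1-[2-methoxy-4-[2-(4-methoxyphenyl)ethyl]-5-(3-methylbut-2-en-1-yl)-6-(propan-2-yloxy)phenyl]butane-1,3-dione | COc1ccc(CCc2cc(OC)c(C(=O)CC(=O)C(F)(F)F)c(OC(C)C)c2CC=C(C)C)cc1
F3 | step 7 | 2-diazo-1-[2-methoxy-4-[2-(4-methoxyphenyl)ethyl]-5-(3-methylbut-2-en-1-yl)-6-(propan-2-yloxy)phenyl]ethan-1-one | COc1ccc(CCc2cc(OC)c(C(=O)C=[N+]=[N-])c(OC(C)C)c2CC=C(C)C)cc1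
F4 | step 7 | 5-methoxy-7-[2-(4-methoxyphenyl)ethyl]-2,2-dimethyl-8-(3-methylbut-2-en-1-yl)-2,3-dihydro-4H-chromen-4-one | COc1ccc(CCc2cc(OC)c3C(=O)CC(C)(C)Oc3c2CC=C(C)C)cc1
F5 | step 7 | 5-methoxy-7-[2-(4-methoxyphenyl)ethyl]-2,2-dimethyl-8-(3-methylbut-2-en-1-yl)-3,4-dihydro-2H-chromen-4-ol (racemic) | COc1ccc(CCc2cc(OC)c3C(O)CC(C)(C)Oc3c2CC=C(C)C)cc1
F6 | step 9 | racemic 4-{5-hydroxy-7-[2-(4-hydroxyphenyl)ethyl]-2,2-dimethyl-8-(3-methylbut-2-en-1-yl)-2H-chromen-6-yl}-7-[2-(4-hydroxyphenyl)ethyl]-2,2-dimethyl-8-(3-methylbut-2-en-1-yl)-3,4-dihydro-2H-chromen-5-ol | CC(C)=CCc1c(CCc2ccc(O)cc2)c(C2CC(C)(C)Oc3c(CC=C(C)C)c(CCc4ccc(O)cc4)cc(O)c32)c(O)c2c1OC(C)(C)C=C2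
F7 | step 4 | 2-bromo-1-methoxy-5-[2-(4-methoxyphenyl)ethyl]-3-[(2-methylbut-3-yn-2-yl)oxy]benzene | COc1ccc(CCc2cc(OC)c(Br)c(OC(C)(C)C#C)c2)cc1
F8 | step 4 | 2-bromo-1-methoxy-5-[2-(4-methoxyphenyl)ethyl]-3-[(2-methylbut-3-en-2-yl)oxy]benzene | COc1ccc(CCc2cc(OC)c(Br)c(OC(C)(C)C=C)c2)cc1
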